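## Retrosynthetic overview

1. Endgame: the isopropenyl group is traced back to a tertiary carbinol on C2 (dehydration comes last). The C3–O acyl bond is traced back to (Z)-4-acetoxy-2-methylbut-2-enoic acid, whose Z geometry is the ring geometry of 3-methylfuran-2(5H)-one.
2. Feature on which the route rests: in the benzofuran core, C3a is ortho to O1 (carried by C7a) and para to the C6 hydroxyl, which makes it C5 of 2,4-dihydroxyacetophenone. C3–C2–C(CH3)2 is the carbon chain of epoxidised prenal.
3. Key disconnection: the dihydrofuran ring (O1, C2, C3, C3a, C7a) is cut at C3–C3a and at O1–C2. This leads back to a magnesium bis(phenolate) and (S)-3,3-dimethyloxirane-2-carbaldehyde, and both bonds are made in one flask.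
4. Site control: metal phenolates of 2,4-dihydroxyacetophenone normally react at C3, between the two oxygens, so C3 carries an iodine through the key step (one step on, one step off).
5. Ring order and chirality: the benzene ring is bought and the dihydrofuran ring is the only ring formed. All absolute configuration stems from one Sharpless epoxidation of prenol with D-(−)-diethyl tartrate.

Key step: step 4

Numbering used below: acetophenone numbering (C1 bears the acetyl group) for the monocyclic aromatic compounds, and benzofuran numbering (O1, C2, C3, C3a, C4 to C7, C7a) for the bicyclic ones.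

## Route

Step 1
Reactants: 1 resacetophenone (2,4-dihydroxyacetophenone)
Product: 2 iodoresacetophenone (2,4-dihydroxy-3-iodoacetophenone)
Conditions: I2 (0.4 equiv), HIO3 (0.2 equiv), EtOH–H2O, rt
Reagents that add atoms: iodine, II; iodic acid, OI(=O)=O
Why: Electrophilic aromatic iodination with I2/HIO3 should go to C3, the enol-like carbon between the two oxygens that the hydrogen-bonded 2-hydroxyl/acetyl chelate activates most and that phenolate-type reactions of 1 (Claisen rearrangement of its 4-allyl ether, chromene formation with enals) also choose, so that this competing site is closed before step 4.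

Step 2
Reactants: 3 prenol (3-methylbut-2-en-1-ol)
Product: 4 (R)-(3,3-dimethyloxiran-2-yl)methanol
Conditions: Ti(OiPr)4 (cat.), D-(−)-diethyl tartrate (cat.), t-BuOOH, 4 Å MS, CH2Cl2, −20 °C; non-aqueous work-up, distillation
Reagents that add atoms: tert-butyl hydroperoxide, CC(C)(C)OO
Why: Sharpless asymmetric epoxidation, in which the titanium/D-(−)-tartrate complex delivers oxygen to the alkene face that gives the (R)-epoxy alcohol and thereby sets the carbon that becomes C2.

Step 3
Reactants: 4 (R)-(3,3-dimethyloxiran-2-yl)methanol
Product: 5 (S)-3,3-dimethyloxirane-2-carbaldehyde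
Conditions: (n-Pr4N)RuO4 (cat.), NMO, 4 Å MS, CH2Cl2, rt; filtration through silica, used as a CH2Cl2 solution
Reagents that add atoms: none
Why: Ley–Griffith oxidation stops at the aldehyde under neutral, water-free conditions that leave the epoxide and its stereocentre alone (the descriptor changes from R to S only because CHO outranks the ring carbon).

Step 4
Reactants: 2 iodoresacetophenone (2,4-dihydroxy-3-iodoacetophenone); 5 (S)-3,3-dimethyloxirane-2-carbaldehyde
Product: 8 (2S,3S)-5-acetyl-2-(2-hydroxypropan-2-yl)-7-iodo-2,3-dihydro-1-benzofuran-3,6-diol (trans), via bis(bromomagnesium) phenolate 6 (not isolated), via syn epoxy alcohol 7 (not isolated)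
Conditions: 2, EtMgBr (2.0 equiv), Et2O–THF, −20 to 0 °C, then solvent exchange to CH2Cl2; 5 (1.0 equiv), CH2Cl2, −20 °C to rt, sonication; then MeOH, K2CO3 (3 equiv), rt
Reagents that add atoms: none
Why: Proposed new method: the aldehyde of 5 binds the bromomagnesium centre on O4 of 6 and is passed to the adjacent ring carbon C5 through a six-membered cyclic transition state, and rearomatisation of the dienone leaves the magnesium salt of 7 (bond C3–C3a). The closest known reaction types are the ortho-specific hydroxyalkylation of bromomagnesium phenolates by alpha-oxygenated chiral aldehydes in non-donor solvents and the base-induced cyclisation of ortho-(2,3-epoxyalkyl)phenols, whereas their tandem use on an epoxy aldehyde and on an acetyl-bearing ring is without precedent. C3 is set in the addition, because the unsolvated magnesium in CH2Cl2 should also hold the epoxide oxygen and the ring carbon then reaches the chelated carbonyl from the side of the small hydrogen on the oxirane carbon, which gives the syn (S)-carbinol. After the change to K2CO3/MeOH the O4 phenoxide opens the oxirane at its secondary carbon in a 5-exo-tet closure (bond O1–C2) with a single inversion of the Sharpless-derived centre, so that syn-7 becomes the trans-2,3-disubstituted dihydrofuran ring and the tertiary carbinol is released. Site selectivity is secured by the substrate itself, since the iodine at C3 and the acetyl group at C1 leave C5 as the only open carbon ortho to a phenolate oxygen. The 5-exo course (rather than 6-endo attack at the tertiary carbon) and the absence of Payne migration are secured by precipitating the Lewis acidic magnesium as MgCO3 and by a base that ionises the phenol but not the C3 alcohol.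

Step 5
Reactants: 8 (2S,3S)-5-acetyl-2-(2-hydroxypropan-2-yl)-7-iodo-2,3-dihydro-1-benzofuran-3,6-diol
Product: 9 (2S,3S)-5-acetyl-2-(2-hydroxypropan-2-yl)-2,3-dihydro-1-benzofuran-3,6-diol (trans triol)
Conditions: Pd(OAc)2 (cat.), PPh3, HCO2Na, DMF, 60–80 °C
Reagents that add atoms: none
Why: Palladium-catalysed formate hydrodehalogenation, in which zerovalent palladium inserts into the aryl carbon–iodine bond and formate supplies hydride with loss of CO2, should remove the blocking group without touching the ketone, the benzylic alcohol or either stereocentre.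

Step 6
Reactants: 10 alpha-methylbutenolide (3-methylfuran-2(5H)-one)
Product: 13 PMB (Z)-4-acetoxy-2-methylbut-2-enoate (PMB = 4-methoxybenzyl), via potassium hydroxy carboxylate 11 (not isolated), via PMB hydroxy ester 12 (not isolated)
Conditions: KOH (1.0 equiv), H2O–THF, 0 °C to rt, evaporation to dryness; PMBCl, Bu4NI (cat.), DMF, rt; then Ac2O, pyridine, DMAP (cat.), 0 °C
Reagents that add atoms: potassium hydroxide, [K+].[OH-]; 4-methoxybenzyl chloride, COc1ccc(CCl)cc1; acetic anhydride, CC(=O)OC(C)=O
Why: Lactone saponification, carboxylate O-alkylation and acetylation are run in one flask, so that the Z geometry, which is the cis geometry of the butenolide ring, is never disturbed and the hydroxy ester 12 is acetylated at once before it can close back to 10.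

Step 7
Reactants: 13 PMB (Z)-4-acetoxy-2-methylbut-2-enoate
Product: 14 (Z)-4-acetoxy-2-methylbut-2-enoic acid
Conditions: TFA, anisole, CH2Cl2, 0 °C
Reagents that add atoms: none
Why: Acidolysis of a 4-methoxybenzyl ester (ionisation to the stabilised benzyl cation, which anisole traps by Friedel–Crafts alkylation) should free the acid while the primary acetate and the Z-alkene stay as they are.

Step 8
Reactants: 9 (2S,3S)-5-acetyl-2-(2-hydroxypropan-2-yl)-2,3-dihydro-1-benzofuran-3,6-diol; 14 (Z)-4-acetoxy-2-methylbut-2-enoic acid
Product: 16 (2S,3S)-5-acetyl-6-hydroxy-2-(2-hydroxypropan-2-yl)-2,3-dihydro-1-benzofuran-3-yl (Z)-4-acetoxy-2-methylbut-2-enoate, via acid chloride 15 (not isolated)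
Conditions: 14, 1-chloro-N,N,2-trimethylprop-1-en-1-amine (Ghosez reagent), CH2Cl2, 0 °C; then 9, 2,4,6-collidine, CH2Cl2, −20 °C to rt
Reagents that add atoms: none
Why: Esterification through an acid chloride made under neutral conditions with the Ghosez reagent and coupled with a hindered, non-nucleophilic pyridine base avoids the addition–elimination that turns angelate-type acyl donors into their E isomers, the secondary C3 alcohol should react ahead of the tertiary carbinol (steric shielding) and of the C6 phenol (hydrogen-bonded to the acetyl group and not ionised by collidine), and the C3–O bond is not broken, so C3 keeps its configuration.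

Step 9
Reactants: 16 (2S,3S)-5-acetyl-6-hydroxy-2-(2-hydroxypropan-2-yl)-2,3-dihydro-1-benzofuran-3-yl (Z)-4-acetoxy-2-methylbut-2-enoate
Product: 18 (2R,3S)-5-acetyl-6-hydroxy-2-(prop-1-en-2-yl)-2,3-dihydro-1-benzofuran-3-yl (Z)-4-acetoxy-2-methylbut-2-enoate (CNP0273504.1), via tertiary sulfamate 17 (not isolated)
Conditions: Burgess reagent (methyl N-(triethylammoniosulfonyl)carbamate), toluene, rt then 50 °C
Reagents that add atoms: none
Why: Burgess dehydration, a thermal syn (Ei) elimination of the tertiary sulfamate 17 under nearly neutral conditions, should take one of the six methyl hydrogens rather than the single C2 hydrogen, which is flanked by two carbon–oxygen bonds and can reach the syn-periplanar geometry only against the ring substituents, and it leaves C2, C3, the benzylic ester and the allylic acetate untouched (the C2 descriptor changes from S to R only through the change in substituent priority).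

## Compound list

1 | 2,4-dihydroxyacetophenone (resacetophenone) | CC(=O)c1ccc(O)cc1O | starting material
2 | 2,4-dihydroxy-3-iodoacetophenone | CC(=O)c1ccc(O)c(I)c1O | intermediate
3 | prenol (3-methylbut-2-en-1-ol) | CC(C)=CCO | starting material
4 | (R)-(3,3-dimethyloxiran-2-yl)methanol | CC1(C)O[C@@H]1CO | intermediate
5 | (S)-3,3-dimethyloxirane-2-carbaldehyde | CC1(C)O[C@@H]1C=O | intermediate
6 | bis(bromomagnesium) O2,O4-phenolate of 2 (not isolated) | CC(=O)c1ccc(O[Mg]Br)c(I)c1O[Mg]Br | intermediate
7 | 1-{2,4-dihydroxy-5-[(S)-[(2R)-3,3-dimethyloxiran-2-yl](hydroxy)methyl]-3-iodophenyl}ethan-1-one, syn epoxy alcohol, present as its magnesium salt (not isolated) | CC1(C)O[C@@H]1[C@@H](O)c2cc(C(C)=O)c(O)c(I)c2O | intermediate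
8 | (2S,3S)-5-acetyl-2-(2-hydroxypropan-2-yl)-7-iodo-2,3-dihydro-1-benzofuran-3,6-diol (trans) | CC(C)(O)[C@H]1Oc2c(I)c(O)c(C(C)=O)cc2[C@@H]1O | intermediate
9 | (2S,3S)-5-acetyl-2-(2-hydroxypropan-2-yl)-2,3-dihydro-1-benzofuran-3,6-diol (trans triol) | CC(C)(O)[C@H]1Oc2cc(O)c(C(C)=O)cc2[C@@H]1O | intermediate
10 | 3-methylfuran-2(5H)-one | CC1=CCOC1=O | starting material
11 | potassium (Z)-4-hydroxy-2-methylbut-2-enoate (not isolated) | [K+].[O-]C(=O)/C(C)=C\CO | intermediate
12 | 4-methoxybenzyl (Z)-4-hydroxy-2-methylbut-2-enoate (not isolated) | COc1ccc(COC(=O)/C(C)=C\CO)cc1 | intermediate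
13 | 4-methoxybenzyl (Z)-4-acetoxy-2-methylbut-2-enoate | COc1ccc(COC(=O)/C(C)=C\COC(C)=O)cc1 | intermediate
14 | (Z)-4-acetoxy-2-methylbut-2-enoic acid | OC(=O)/C(C)=C\COC(C)=O | intermediate
15 | (Z)-4-acetoxy-2-methylbut-2-enoyl chloride (not isolated) | ClC(=O)/C(C)=C\COC(C)=O | intermediate
16 | (2S,3S)-5-acetyl-6-hydroxy-2-(2-hydroxypropan-2-yl)-2,3-dihydro-1-benzofuran-3-yl (Z)-4-acetoxy-2-methylbut-2-enoate | CC(C)(O)[C@H]1Oc2cc(O)c(C(C)=O)cc2[C@@H]1OC(=O)/C(C)=C\COC(C)=O | intermediate
17 | triethylammonium salt of the N-(methoxycarbonyl)sulfamate ester of the tertiary alcohol of 16 (not isolated) | CC[NH+](CC)CC.COC(=O)[N-]S(=O)(=O)OC(C)(C)[C@H]1Oc2cc(O)c(C(C)=O)cc2[C@@H]1OC(=O)/C(C)=C\COC(C)=O | intermediate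
18 | (2R,3S)-5-acetyl-6-hydroxy-2-(prop-1-en-2-yl)-2,3-dihydro-1-benzofuran-3-yl (Z)-4-acetoxy-2-methylbut-2-enoate, trans (CNP0273504.1) | C=C(C)[C@H]1Oc2cc(O)c(C(C)=O)cc2[C@@H]1OC(=O)/C(C)=C\COC(C)=O | target

## Step count and risks

Total number of steps: 9.
Longest linear sequence: 6 steps (3 → 4 → 5 → 8 → 9 → 16 → 18, which are steps 2, 3, 4, 5, 8 and 9).

**Risk 1 (step 4).**
- What may go wrong:
  - Carbon–carbon bond formation may be slow, because the ring carries an acetyl group and an iodine and the bis(magnesium) salt dissolves poorly.
  - Bromide may open the epoxide at the Lewis acidic metal before the base is added.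
  - The epoxide oxygen may bind the metal only weakly, which would give poor facial selectivity at C3.
  - An aldol reaction may occur at the acetyl methyl group.
- Fallback: it uses known chemistry, sets out from 1 and 5, and comes back at 16. Iodination of 1 under acidic, non-phenolate conditions (ICl, AcOH) should go to C5, as bromination and nitration do, and give 2,4-dihydroxy-5-iodoacetophenone F1. Ac2O/pyridine then gives 4-acetyl-6-iodobenzene-1,3-diyl diacetate F2. Nozaki–Hiyama–Kishi coupling of F2 with 5 (CrCl2, NiCl2 cat., DMF, rt) forms C3–C3a at the carbon that bore the iodine and tolerates the ketone, the esters and the epoxide. It should follow the open Felkin-type model and give mainly the anti epoxy alcohol F3. K2CO3/MeOH removes both acetates and closes the ring 5-exo to the cis triol F4. Mitsunobu esterification of F4 with 14 (PPh3, DIAD, toluene, 0 °C) inverts C3 and gives 16. Any syn adduct from the coupling ends as 9 and follows step 8, so both carbinol epimers are usable.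

**Risk 2 (step 8).**
- What may go wrong:
  - The activated acyl group may isomerise from Z to E.
  - Gamma-deprotonation may lead to a vinylketene.
  - The acid chloride may be lost by closure back to the butenolide.
  - Acylation may compete at the phenol.
- Fallback: it sets out from 9 and comes back at 16, and it builds the Z-alkene on the substrate instead of carrying it through acyl activation. Carbodiimide esterification of 9 with 2-[bis(2,2,2-trifluoroethoxy)phosphoryl]propanoic acid (EDC, DMAP cat., CH2Cl2) gives the C3 phosphonopropanoate F5. A Still–Gennari olefination of F5 with 2-oxoethyl acetate (KN(SiMe3)2, 2 equiv, 18-crown-6, THF, −78 °C) then gives 16.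

**Risk 3 (step 9).**
- What may go wrong:
  - Elimination may go toward the C2 hydrogen instead of a methyl group.
  - The phenol may be sulfamoylated.
  - The C3 carboxylate may be lost on warming, with aromatisation of the five-membered ring.
- Fallback: it sets out from 9 and 15 and comes back at 18. The dehydration is moved ahead of the ester, so the labile benzylic ester never meets it. TESCl/imidazole silylates the C3 alcohol and the phenol but not the tertiary carbinol, giving the bis(triethylsilyl) ether F6. SOCl2/pyridine at −20 °C (E2-type loss of the chlorosulfite, the classical dehydration of 2-(2-hydroxypropan-2-yl)dihydrobenzofurans) gives the isopropenyl bis(silyl) ether F7. Et3N·3HF frees the isopropenyl diol F8. Acylation of F8 with 15 under the conditions of step 8 then gives 18.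

## Further compounds

F1 | step 4 | 2,4-dihydroxy-5-iodoacetophenone | CC(=O)c1cc(I)c(O)cc1O
F2 | step 4 | 4-acetyl-6-iodobenzene-1,3-diyl diacetate | CC(=O)Oc1cc(OC(C)=O)c(C(C)=O)cc1I
F3 | step 4 | 4-acetyl-6-{(R)-[(2R)-3,3-dimethyloxiran-2-yl](hydroxy)methyl}benzene-1,3-diyl diacetate (anti epoxy alcohol) | CC1(C)O[C@@H]1[C@H](O)c2cc(C(C)=O)c(OC(C)=O)cc2OC(C)=O
F4 | step 4 | (2S,3R)-5-acetyl-2-(2-hydroxypropan-2-yl)-2,3-dihydro-1-benzofuran-3,6-diol (cis triol) | CC(C)(O)[C@H]1Oc2cc(O)c(C(C)=O)cc2[C@H]1O
F5 | step 8 | (2S,3S)-5-acetyl-6-hydroxy-2-(2-hydroxypropan-2-yl)-2,3-dihydro-1-benzofuran-3-yl 2-[bis(2,2,2-trifluoroethoxy)phosphoryl]propanoate (C3 phosphonopropanoate, epimers at the phosphonate carbon) | CC(C)(O)[C@H]1Oc2cc(O)c(C(C)=O)cc2[C@@H]1OC(=O)C(C)P(=O)(OCC(F)(F)F)OCC(F)(F)F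
F6 | step 9 | 1-[(2S,3S)-2-(2-hydroxypropan-2-yl)-3,6-bis(triethylsilyloxy)-2,3-dihydro-1-benzofuran-5-yl]ethan-1-one (bis(triethylsilyl) ether) | CC(C)(O)[C@H]1Oc2cc(O[Si](CC)(CC)CC)c(C(C)=O)cc2[C@@H]1O[Si](CC)(CC)CC
F7 | step 9 | 1-[(2R,3S)-2-(prop-1-en-2-yl)-3,6-bis(triethylsilyloxy)-2,3-dihydro-1-benzofuran-5-yl]ethan-1-one (isopropenyl bis(silyl) ether) | C=C(C)[C@H]1Oc2cc(O[Si](CC)(CC)CC)c(C(C)=O)cc2[C@@H]1O[Si](CC)(CC)CC
F8 | step 9 | (2R,3S)-5-acetyl-2-(prop-1-en-2-yl)-2,3-dihydro-1-benzofuran-3,6-diol (isopropenyl diol) | C=C(C)[C@H]1Oc2cc(O)c(C(C)=O)cc2[C@@H]1O
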